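**Plan**

- Retrosynthesis: the tetrahydrofuran is cut at O1–C2 (benzylic ether) and C2–C3 (aldol) to a β-(arylmethyl)-γ-butyrolactone; the lactone O–CH2 bond (O1–C5 of the target) is cut back to a cyclobutanone; the four-membered ring goes back to an allyl arene and dichloroketene, the allyl group to an aryl bromide, and the dihydrobenzofuran (O1–C2 and C2–C3) to an arylacetyl imide and a vanillin ether.
- Enabling feature: C4 of the tetrahydrofuran carries the arylmethyl group and two one-carbon arms, C5 (bonded to O1) and C3 (bearing the CH2OH carbon). If that CH2OH carbon is a carbonyl bonded to both C3 and C5, C4 is the prochiral C3 of a 3-(arylmethyl)cyclobutanone with enantiotopic ring CH2 groups, and inserting oxygen next to one of them makes O1–C5 and the C4 stereocentre in one event.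
- Forward order: dihydrobenzofuran first (aldol, reduction, acid closure), then allylation, the cyclobutanone ([2+2], dechlorination), its ring expansion to the lactone, the tetrahydrofuran (aldol, reduction, acid closure), and desilylation.
- Stereochemistry: dihydrobenzofuran C3 comes from the (S)-4-benzyloxazolidinone auxiliary and C2 from trans-selective cation capture; tetrahydrofuran C4 comes from the chiral scandium catalyst, C3 from enolate attack anti to the C4 substituent, and C2 from trans-selective cation capture.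

Key step: step 15

Remark: which antipode of the N,N'-dioxide ligand gives the (S)-lactone cannot be read from the structure; it is assumed to be assigned in a trial on 3-benzylcyclobutanone, and the route is written for that antipode.

Abbreviations: Ar1 = 3-methoxy-4-(triisopropylsilyloxy)phenyl; Ar2 = 4-methoxy-3-(triisopropylsilyloxy)phenyl; DBF = (2S,3R)-3-[(tert-butyldimethylsilyloxy)methyl]-4-methoxy-2-Ar1-2,3-dihydrobenzofuran-6-yl.

**Route**

Step 1
Reactants: 1 vanillin
Product: 2 3-methoxy-4-(triisopropylsilyloxy)benzaldehyde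
Conditions: TIPSCl, imidazole, DMF, rt
Reagents that add atoms: triisopropylsilyl chloride, CC(C)[Si](Cl)(C(C)C)C(C)C
Why: Imidazole-promoted O-silylation of a phenol; the bulky aryl silyl ether is chosen because it should survive the acidic, basic and hydride steps until fluoride removes it at the end.

Step 2
Reactants: 3 isovanillin
Product: 4 4-methoxy-3-(triisopropylsilyloxy)benzaldehyde
Conditions: TIPSCl, imidazole, DMF, rt
Reagents that add atoms: triisopropylsilyl chloride, CC(C)[Si](Cl)(C(C)C)C(C)C
Why: The same phenol O-silylation, giving the aldehyde partner for the late aldol step.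

Step 3
Reactants: 5 4-bromo-2,6-dimethoxybenzaldehyde
Product: 6 4-bromo-2-hydroxy-6-methoxybenzaldehyde
Conditions: BCl3 (1.2 equiv), CH2Cl2, −78 → 0 °C; H2O
Reagents that add atoms: none
Why: Chelation-directed Lewis-acid ether cleavage, in which boron bound to the formyl oxygen removes one ortho methyl ether, the resulting chelate stops the second cleavage, and the equivalence of the two methoxy groups allows only one product.

Step 4
Reactants: 6 4-bromo-2-hydroxy-6-methoxybenzaldehyde
Product: 7 4-bromo-2-methoxy-6-(methoxymethoxy)benzaldehyde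
Conditions: MOMCl, i-Pr2NEt, CH2Cl2, 0 °C → rt
Reagents that add atoms: chloromethyl methyl ether, COCCl
Why: O-alkylation of the phenol to the methoxymethyl acetal, which tolerates the basic homologation and hydrolysis and later leaves under the acid that closes the dihydrobenzofuran.

Step 5
Reactants: 7 4-bromo-2-methoxy-6-(methoxymethoxy)benzaldehyde
Product: 9 2-[4-bromo-2-methoxy-6-(methoxymethoxy)phenyl]acetonitrile, via 4-tosyl-2-oxazoline 8 (not isolated)
Conditions: TosMIC, KOt-Bu, DME, −40 °C; then MeOH, reflux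
Reagents that add atoms: p-toluenesulfonylmethyl isocyanide, Cc1ccc(cc1)S(=O)(=O)C[N+]#[C-]
Why: van Leusen reductive cyanation, in which the TosMIC anion adds to the aldehyde and closes to the oxazoline, and methanolysis then expels sulfinate and methyl formate to leave the one-carbon-homologated nitrile.

Step 6
Reactants: 9 2-[4-bromo-2-methoxy-6-(methoxymethoxy)phenyl]acetonitrile
Product: 10 2-[4-bromo-2-methoxy-6-(methoxymethoxy)phenyl]acetic acid
Conditions: KOH, EtOH–H2O, reflux; then 1 M HCl to pH 3, 0 °C
Reagents that add atoms: water, O; potassium hydroxide, [K+].[OH-]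
Why: Base hydrolysis of a nitrile to the carboxylic acid, to which the aryl bromide, the methyl ether and the acetal are inert, with a cold and brief acidification that should spare the acetal.

Step 7
Reactants: 10 2-[4-bromo-2-methoxy-6-(methoxymethoxy)phenyl]acetic acid; 11 (S)-4-benzyl-2-oxazolidinone
Product: 13 (S)-4-benzyl-3-{2-[4-bromo-2-methoxy-6-(methoxymethoxy)phenyl]acetyl}oxazolidin-2-one, via mixed pivalic anhydride 12 (not isolated)
Conditions: PivCl, Et3N, THF, −20 °C; then 11, LiCl, rt
Reagents that add atoms: none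
Why: N-acylation of the oxazolidinone through the mixed anhydride, a variant that needs no organolithium and therefore leaves the aryl bromide alone.

Step 8
Reactants: 13 the arylacetyl imide; 2 3-methoxy-4-(triisopropylsilyloxy)benzaldehyde
Product: 15 (S)-4-benzyl-3-{(2S,3S)-2-[4-bromo-2-methoxy-6-(methoxymethoxy)phenyl]-3-hydroxy-3-Ar1-propanoyl}oxazolidin-2-one, via Z-boron enolate 14 (not isolated)
Conditions: Bu2BOTf, i-Pr2NEt, CH2Cl2, 0 °C; then 2, −78 → 0 °C; pH 7 buffer, MeOH, H2O2
Reagents that add atoms: none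
Why: Evans syn-aldol reaction, in which the Z-boron enolate reacts through a closed chair transition state on the face away from the benzyl group of the auxiliary, so the aryl-bearing carbon (later C3 of the dihydrobenzofuran) becomes S and the carbinol forms syn to it.

Step 9
Reactants: 15 the syn-aldol imide
Product: 16 (1S,2R)-2-[4-bromo-2-methoxy-6-(methoxymethoxy)phenyl]-1-Ar1-propane-1,3-diol
Conditions: LiBH4, THF–MeOH, 0 °C
Reagents that add atoms: none
Why: Reductive cleavage of the N-acyloxazolidinone to the primary alcohol, a standard auxiliary removal that touches neither stereocentre (the descriptor of the aryl-bearing carbon changes to R only through the priority rules).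

Step 10
Reactants: 16 the acetal-protected diol
Product: 18 [(2S,3R)-6-bromo-4-methoxy-2-Ar1-2,3-dihydrobenzofuran-3-yl]methanol, via phenol triol 17 (not isolated)
Conditions: HCl (1 M in MeOH), 40 °C
Reagents that add atoms: none
Why: Acid cleavage of the methoxymethyl acetal followed by SN1 cyclodehydration, in which the electron-rich benzylic carbinol ionises and the neighbouring phenol captures the cation anti to the CH2OH group on C3, so C2 should become S (trans) under control of the C3 centre whatever the carbinol configuration was.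

Step 11
Reactants: 18 the dihydrobenzofuran alcohol
Product: 19 (2S,3R)-6-bromo-3-[(tert-butyldimethylsilyloxy)methyl]-4-methoxy-2-Ar1-2,3-dihydrobenzofuran (DBF–Br)
Conditions: TBSCl, imidazole, DMF, rt
Reagents that add atoms: tert-butyldimethylsilyl chloride, CC(C)(C)[Si](C)(C)Cl
Why: Silylation of the primary alcohol, needed because a free hydroxyl would be acylated by trichloroacetyl chloride in step 13.

Step 12
Reactants: 19 DBF–Br
Product: 20 (2S,3R)-6-allyl-3-[(tert-butyldimethylsilyloxy)methyl]-4-methoxy-2-Ar1-2,3-dihydrobenzofuran (DBF–allyl)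
Conditions: allylSnBu3, Pd(PPh3)4 (5 mol%), toluene, 100 °C
Reagents that add atoms: allyltributylstannane, C=CC[Sn](CCCC)(CCCC)CCCC
Why: Stille allylation of an unhindered aryl bromide with zerovalent palladium under neutral conditions, chosen over a base- or fluoride-promoted coupling because the aryl silyl ether would not tolerate those.

Step 13
Reactants: 20 DBF–allyl
Product: 21 2,2-dichloro-3-(DBF-methyl)cyclobutan-1-one (both epimers at the ring carbon)
Conditions: Cl3CCOCl, Zn–Cu couple, Et2O–DME, 0 °C → rt
Reagents that add atoms: trichloroacetyl chloride, ClC(Cl)(Cl)C(Cl)=O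
Why: [2+2] cycloaddition of dichloroketene, generated in the flask, to the terminal alkene with the usual regiochemistry (CCl2 next to the substituted carbon); the new ring stereocentre forms as a mixture and is erased in the next step.

Step 14
Reactants: 21 the dichlorocyclobutanone
Product: 22 3-(DBF-methyl)cyclobutan-1-one
Conditions: Zn dust, NH4Cl, MeOH, rt
Reagents that add atoms: none
Why: Reductive dechlorination of an α,α-dichloroketone by zinc under nearly neutral conditions, giving a four-membered ring with a mirror plane through C1 and C3 so that only the dihydrobenzofuran stereocentres remain.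

Step 15
Reactants: 22 3-(DBF-methyl)cyclobutan-1-one
Product: 24 (S)-4-(DBF-methyl)dihydrofuran-2(3H)-one, via Criegee adduct 23 (not isolated)
Conditions: Sc(OTf)3 (10 mol%), chiral N,N'-dioxide ligand (amino-acid-derived bis-anilide, 10 mol%), m-CPBA (1.2 equiv), EtOAc, −20 °C
Reagents that add atoms: 3-chloroperbenzoic acid, OOC(=O)c1cccc(Cl)c1
Why: The scandium-bound ketone adds the peracid to give the Criegee adduct 23, and one ring CH2 then migrates from carbon to oxygen antiperiplanar to the breaking O–O bond with loss of 3-chlorobenzoate, the strain of the four-membered ring making the shift fast at low temperature. The closest known reaction type is the catalytic asymmetric Baeyer–Villiger desymmetrisation of 3-substituted cyclobutanones to β-substituted γ-butyrolactones with chiral Lewis acid and peracid. The five-membered lactone arises by ring expansion (a 1,2-alkyl shift, four atoms to five) that forms the O–CH2 bond destined to be O1–C5 of the target. The new stereocentre (C4 of the target, S in 24) is set by the chiral ligand sphere on scandium alone, because the cyclobutanone ring of 22 is achiral and the dihydrobenzofuran centres are too remote to bias it. The step needs selection between two enantiotopic migrating methylenes (both give the same constitution, so no regiochemical question arises) and oxidation of the ketone in preference to the electron-rich arenes, which the strain-accelerated rearrangement at −20 °C and the near-stoichiometric peracid should secure.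

Step 16
Reactants: 24 the (S)-lactone; 4 4-methoxy-3-(triisopropylsilyloxy)benzaldehyde
Product: 26 (3R,4S)-3-[hydroxy(Ar2)methyl]-4-(DBF-methyl)dihydrofuran-2(3H)-one (both carbinol epimers), via lithium enolate 25 (not isolated)
Conditions: LiN(i-Pr)2, THF, −78 °C; then 4, −78 °C; NH4Cl (aq) at −78 °C
Reagents that add atoms: none
Why: Aldol addition of the lactone lithium enolate, in which the aldehyde enters anti to the substituent on C4 to give the 3,4-trans lactone (C3 = R), while the carbinol centre forms as a mixture that converges in step 18.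

Step 17
Reactants: 26 the aldol lactone
Product: 27 (2S,3S)-2-[hydroxy(Ar2)methyl]-3-(DBF-methyl)butane-1,4-diol (both carbinol epimers)
Conditions: LiAlH4, THF, 0 °C
Reagents that add atoms: none
Why: Hydride reduction of the lactone to the 1,4-diol without change at any stereocentre, after which the former carbonyl carbon is the CH2OH group that will sit cis to the arylmethyl group once the new ring is closed through the benzylic carbon.

Step 18
Reactants: 27 the triol
Product: 29 [(2R,3S,4S)-2-Ar2-4-(DBF-methyl)tetrahydrofuran-3-yl]methanol, via benzylic cation 28 (not isolated)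
Conditions: CSA (10 mol%), CH2Cl2, 0 °C, short contact time; then Et3N
Reagents that add atoms: none
Why: Acid-catalysed SN1 etherification, in which the para-methoxy-stabilised benzylic cation is captured by the hydroxyl on the future C5 in a five-membered closure that should outrun both Friedel–Crafts attack by ring A and oxetane formation, the aryl group settling trans to the CH2OH on C3 (C2 = R) under control of that centre so that both carbinol epimers converge.

Step 19
Reactants: 29 the silylated tetrahydrofuran
Product: 30 [(2R,3S,4S)-2-(3-hydroxy-4-methoxyphenyl)-4-{[(2S,3R)-2-(4-hydroxy-3-methoxyphenyl)-3-(hydroxymethyl)-4-methoxy-2,3-dihydrobenzofuran-6-yl]methyl}tetrahydrofuran-3-yl]methanol (CNP0242386.1)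
Conditions: TBAF, THF, 0 °C → rt
Reagents that add atoms: none
Why: Fluoride-mediated desilylation that removes the two aryl triisopropylsilyl ethers and the primary tert-butyldimethylsilyl ether in one operation and touches no stereocentre.

**Compound list**

1 | vanillin (4-hydroxy-3-methoxybenzaldehyde) | COc1cc(C=O)ccc1O | starting material
2 | 3-methoxy-4-(triisopropylsilyloxy)benzaldehyde | COc1cc(C=O)ccc1O[Si](C(C)C)(C(C)C)C(C)C | intermediate
3 | isovanillin (3-hydroxy-4-methoxybenzaldehyde) | COc1ccc(C=O)cc1O | starting material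
4 | 4-methoxy-3-(triisopropylsilyloxy)benzaldehyde | COc1ccc(C=O)cc1O[Si](C(C)C)(C(C)C)C(C)C | intermediate
5 | 4-bromo-2,6-dimethoxybenzaldehyde | COc1cc(Br)cc(OC)c1C=O | starting material
6 | 4-bromo-2-hydroxy-6-methoxybenzaldehyde | COc1cc(Br)cc(O)c1C=O | intermediate
7 | 4-bromo-2-methoxy-6-(methoxymethoxy)benzaldehyde | COCOc1cc(Br)cc(OC)c1C=O | intermediate
8 | 5-[4-bromo-2-methoxy-6-(methoxymethoxy)phenyl]-4-tosyl-4,5-dihydro-1,3-oxazole (formed in the flask, relative configuration not defined) | COCOc1cc(Br)cc(OC)c1C1OC=NC1S(=O)(=O)c1ccc(C)cc1 | intermediate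
9 | 2-[4-bromo-2-methoxy-6-(methoxymethoxy)phenyl]acetonitrile | COCOc1cc(Br)cc(OC)c1CC#N | intermediate
10 | 2-[4-bromo-2-methoxy-6-(methoxymethoxy)phenyl]acetic acid | COCOc1cc(Br)cc(OC)c1CC(=O)O | intermediate
11 | (S)-4-benzyl-2-oxazolidinone | O=C1N[C@@H](Cc2ccccc2)CO1 | starting material
12 | mixed anhydride of 10 with pivalic acid (formed in the flask) | COCOc1cc(Br)cc(OC)c1CC(=O)OC(=O)C(C)(C)C | intermediate
13 | (S)-4-benzyl-3-{2-[4-bromo-2-methoxy-6-(methoxymethoxy)phenyl]acetyl}oxazolidin-2-one | COCOc1cc(Br)cc(OC)c1CC(=O)N1[C@@H](Cc2ccccc2)COC1=O | intermediate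
14 | dibutylboron Z-enolate of 13 (formed in the flask) | COCOc1cc(Br)cc(OC)c1/C=C(\OB(CCCC)CCCC)N1[C@@H](Cc2ccccc2)COC1=O | intermediate
15 | (S)-4-benzyl-3-{(2S,3S)-2-[4-bromo-2-methoxy-6-(methoxymethoxy)phenyl]-3-hydroxy-3-[3-methoxy-4-(triisopropylsilyloxy)phenyl]propanoyl}oxazolidin-2-one | COCOc1cc(Br)cc(OC)c1[C@@H]([C@H](O)c1ccc(O[Si](C(C)C)(C(C)C)C(C)C)c(OC)c1)C(=O)N1[C@@H](Cc2ccccc2)COC1=O | intermediate
16 | (1S,2R)-2-[4-bromo-2-methoxy-6-(methoxymethoxy)phenyl]-1-[3-methoxy-4-(triisopropylsilyloxy)phenyl]propane-1,3-diol | COCOc1cc(Br)cc(OC)c1[C@@H]([C@H](O)c1ccc(O[Si](C(C)C)(C(C)C)C(C)C)c(OC)c1)CO | intermediate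
17 | (1S,2R)-2-(4-bromo-2-hydroxy-6-methoxyphenyl)-1-[3-methoxy-4-(triisopropylsilyloxy)phenyl]propane-1,3-diol (formed in the flask) | COc1cc(Br)cc(O)c1[C@@H]([C@H](O)c1ccc(O[Si](C(C)C)(C(C)C)C(C)C)c(OC)c1)CO | intermediate
18 | [(2S,3R)-6-bromo-4-methoxy-2-[3-methoxy-4-(triisopropylsilyloxy)phenyl]-2,3-dihydrobenzofuran-3-yl]methanol | Brc1cc(OC)c2c(c1)O[C@H](c1ccc(O[Si](C(C)C)(C(C)C)C(C)C)c(OC)c1)[C@H]2CO | intermediate
19 | (2S,3R)-6-bromo-3-[(tert-butyldimethylsilyloxy)methyl]-4-methoxy-2-[3-methoxy-4-(triisopropylsilyloxy)phenyl]-2,3-dihydrobenzofuran (DBF–Br) | Brc1cc(OC)c2c(c1)O[C@H](c1ccc(O[Si](C(C)C)(C(C)C)C(C)C)c(OC)c1)[C@H]2CO[Si](C)(C)C(C)(C)C | intermediate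
20 | (2S,3R)-6-allyl-3-[(tert-butyldimethylsilyloxy)methyl]-4-methoxy-2-[3-methoxy-4-(triisopropylsilyloxy)phenyl]-2,3-dihydrobenzofuran (DBF–allyl) | C=CCc1cc(OC)c2c(c1)O[C@H](c1ccc(O[Si](C(C)C)(C(C)C)C(C)C)c(OC)c1)[C@H]2CO[Si](C)(C)C(C)(C)C | intermediate
21 | 2,2-dichloro-3-(DBF-methyl)cyclobutan-1-one (both epimers at C3 of the cyclobutanone) | O=C1CC(Cc2cc(OC)c3c(c2)O[C@H](c2ccc(O[Si](C(C)C)(C(C)C)C(C)C)c(OC)c2)[C@H]3CO[Si](C)(C)C(C)(C)C)C1(Cl)Cl | intermediate
22 | 3-(DBF-methyl)cyclobutan-1-one (precursor of the key step) | O=C1CC(Cc2cc(OC)c3c(c2)O[C@H](c2ccc(O[Si](C(C)C)(C(C)C)C(C)C)c(OC)c2)[C@H]3CO[Si](C)(C)C(C)(C)C)C1 | intermediate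
23 | 1-hydroxy-3-(DBF-methyl)cyclobutyl 3-chloroperbenzoate (Criegee adduct, formed in the flask, configuration at the peroxy carbon not defined) | OC1(OOC(=O)c2cccc(Cl)c2)CC(Cc2cc(OC)c3c(c2)O[C@H](c2ccc(O[Si](C(C)C)(C(C)C)C(C)C)c(OC)c2)[C@H]3CO[Si](C)(C)C(C)(C)C)C1 | intermediate
24 | (S)-4-(DBF-methyl)dihydrofuran-2(3H)-one (product of the key step) | O=C1C[C@H](Cc2cc(OC)c3c(c2)O[C@H](c2ccc(O[Si](C(C)C)(C(C)C)C(C)C)c(OC)c2)[C@H]3CO[Si](C)(C)C(C)(C)C)CO1 | intermediate
25 | lithium enolate of 24 (formed in the flask) | [Li]OC1=C[C@H](Cc2cc(OC)c3c(c2)O[C@H](c2ccc(O[Si](C(C)C)(C(C)C)C(C)C)c(OC)c2)[C@H]3CO[Si](C)(C)C(C)(C)C)CO1 | intermediate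
26 | (3R,4S)-3-{hydroxy[4-methoxy-3-(triisopropylsilyloxy)phenyl]methyl}-4-(DBF-methyl)dihydrofuran-2(3H)-one (both carbinol epimers) | O=C1OC[C@@H](Cc2cc(OC)c3c(c2)O[C@H](c2ccc(O[Si](C(C)C)(C(C)C)C(C)C)c(OC)c2)[C@H]3CO[Si](C)(C)C(C)(C)C)[C@@H]1C(O)c1ccc(OC)c(O[Si](C(C)C)(C(C)C)C(C)C)c1 | intermediate
27 | (2S,3S)-2-{hydroxy[4-methoxy-3-(triisopropylsilyloxy)phenyl]methyl}-3-(DBF-methyl)butane-1,4-diol (both carbinol epimers) | OC[C@@H](Cc1cc(OC)c2c(c1)O[C@H](c1ccc(O[Si](C(C)C)(C(C)C)C(C)C)c(OC)c1)[C@H]2CO[Si](C)(C)C(C)(C)C)[C@@H](CO)C(O)c1ccc(OC)c(O[Si](C(C)C)(C(C)C)C(C)C)c1 | intermediate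
28 | benzylic cation derived from 27 by loss of the benzylic hydroxyl (formed in the flask) | OC[C@@H](Cc1cc(OC)c2c(c1)O[C@H](c1ccc(O[Si](C(C)C)(C(C)C)C(C)C)c(OC)c1)[C@H]2CO[Si](C)(C)C(C)(C)C)[C@@H](CO)[CH+]c1ccc(OC)c(O[Si](C(C)C)(C(C)C)C(C)C)c1 | intermediate
29 | [(2R,3S,4S)-2-[4-methoxy-3-(triisopropylsilyloxy)phenyl]-4-(DBF-methyl)tetrahydrofuran-3-yl]methanol | COc1ccc([C@@H]2OC[C@@H](Cc3cc(OC)c4c(c3)O[C@H](c3ccc(O[Si](C(C)C)(C(C)C)C(C)C)c(OC)c3)[C@H]4CO[Si](C)(C)C(C)(C)C)[C@H]2CO)cc1O[Si](C(C)C)(C(C)C)C(C)C | intermediate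
30 | CNP0242386.1, [(2R,3S,4S)-2-(3-hydroxy-4-methoxyphenyl)-4-{[(2S,3R)-2-(4-hydroxy-3-methoxyphenyl)-3-(hydroxymethyl)-4-methoxy-2,3-dihydrobenzofuran-6-yl]methyl}tetrahydrofuran-3-yl]methanol | COc1ccc([C@@H]2OC[C@@H](Cc3cc(OC)c4c(c3)O[C@H](c3ccc(O)c(OC)c3)[C@H]4CO)[C@H]2CO)cc1O | target

**Step count and risks**

Total step count: 19. Longest linear sequence: 17 (steps 3 to 19; steps 1 and 2 prepare the two aldehyde partners).

Three steps most likely to fail:

1. Step 15, the oxygen insertion. What may go wrong: the catalyst may discriminate poorly between the two enantiotopic methylenes on this large substrate, and the peracid may begin to oxidise the electron-rich arenes if the rearrangement is slow. The fallback sets out from 22 and returns at 24. Ketone 22 is deprotonated enantioselectively with a chiral lithium amide, LiN[CH(CH3)Ph]2 (antipode assigned on 3-benzylcyclobutanone), in the presence of Et3SiCl at −100 °C, which gives the silyl enol ether (S)-3-(DBF-methyl)-1-(triethylsilyloxy)cyclobut-1-ene F1. Ozonolysis of the enol ether double bond at −78 °C with NaBH4 work-up gives the hydroxy acid (S)-4-hydroxy-3-(DBF-methyl)butanoic acid F2, which lactonises to 24 on acidification.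

2. Step 18, the cationic ring closure. What may go wrong: under acid the benzylic ether can re-ionise, so the kinetically formed tetrahydrofuran is slowly drained into the tetralin that arises by irreversible Friedel–Crafts attack of the electron-rich ring A on the cation, and the trans selectivity may be incomplete. The fallback sets out from 27 and returns at 30. The two primary hydroxyls of 27 are silylated selectively (TBSCl, imidazole, CH2Cl2, 0 °C) to give the bis-silyl ether (2S,3S)-1,4-bis(tert-butyldimethylsilyloxy)-2-[hydroxy(Ar2)methyl]-3-(DBF-methyl)butane F3. The remaining benzylic alcohol is converted under basic conditions (MsCl, Et3N, CH2Cl2, −40 °C) into the benzylic chloride (2S,3S)-1,4-bis(tert-butyldimethylsilyloxy)-2-[chloro(Ar2)methyl]-3-(DBF-methyl)butane F4, which is not isolated. Excess TBAF then removes all five silyl groups, and the alkoxide on the future C5 displaces the chloride in a Williamson closure that gives 30 directly and merges step 19. No acid is present, so the ether cannot re-open, and chloride exchange should let both chloride epimers drain through the faster closure to the trans ether.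

3. Step 13, the ketene cycloaddition. What may go wrong: the zinc chloride formed alongside the ketene may ionise the benzylic C–O bond of the dihydrobenzofuran or strip silyl ethers, and the cycloaddition to the unactivated terminal alkene may stall while the ketene oligomerises. The fallback sets out from 19 and returns at 22. Zinc insertion (Zn dust, LiCl, THF) into commercial 3-(bromomethyl)cyclobutan-1-one gives (3-oxocyclobutyl)methylzinc bromide F5, which is joined to aryl bromide 19 in a Negishi coupling [Pd(OAc)2, SPhos, THF, 50 °C]. This forms the aryl–CH2 bond and delivers 22 without passing through 20 and 21.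

**Further compounds**

F1 | step 15 | (S)-3-(DBF-methyl)-1-(triethylsilyloxy)cyclobut-1-ene | CC[Si](CC)(CC)OC1=C[C@@H](Cc2cc(OC)c3c(c2)O[C@H](c2ccc(O[Si](C(C)C)(C(C)C)C(C)C)c(OC)c2)[C@H]3CO[Si](C)(C)C(C)(C)C)C1
F2 | step 15 | (S)-4-hydroxy-3-(DBF-methyl)butanoic acid | OC[C@@H](Cc1cc(OC)c2c(c1)O[C@H](c1ccc(O[Si](C(C)C)(C(C)C)C(C)C)c(OC)c1)[C@H]2CO[Si](C)(C)C(C)(C)C)CC(=O)O
F3 | step 18 | (2S,3S)-1,4-bis(tert-butyldimethylsilyloxy)-2-{hydroxy[4-methoxy-3-(triisopropylsilyloxy)phenyl]methyl}-3-(DBF-methyl)butane | CC(C)(C)[Si](C)(C)OC[C@@H](Cc1cc(OC)c2c(c1)O[C@H](c1ccc(O[Si](C(C)C)(C(C)C)C(C)C)c(OC)c1)[C@H]2CO[Si](C)(C)C(C)(C)C)[C@@H](CO[Si](C)(C)C(C)(C)C)C(O)c1ccc(OC)c(O[Si](C(C)C)(C(C)C)C(C)C)c1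
F4 | step 18 | (2S,3S)-1,4-bis(tert-butyldimethylsilyloxy)-2-{chloro[4-methoxy-3-(triisopropylsilyloxy)phenyl]methyl}-3-(DBF-methyl)butane | CC(C)(C)[Si](C)(C)OC[C@@H](Cc1cc(OC)c2c(c1)O[C@H](c1ccc(O[Si](C(C)C)(C(C)C)C(C)C)c(OC)c1)[C@H]2CO[Si](C)(C)C(C)(C)C)[C@@H](CO[Si](C)(C)C(C)(C)C)C(Cl)c1ccc(OC)c(O[Si](C(C)C)(C(C)C)C(C)C)c1
F5 | step 13 | (3-oxocyclobutyl)methylzinc bromide | O=C1CC(C[Zn]Br)C1
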